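The synthesis rests on cutting the terminal 2,2-disubstituted oxirane at its C(quaternary)–CH2 and CH2–O bonds: the ring CH2 is delivered as dimethyloxosulfonium methylide to the carbonyl carbon of an aryl ketone. This single operation closes the three-membered ring and sets the only stereocentre, the aryl-bearing quaternary oxirane carbon (R), under control of a chiral lanthanum–lithium binaphthoxide catalyst. The feature exploited is that this carbon carries the arene, the CH2O–isovalerate arm and the ring oxygen, exactly the substitution of a phenacyl ester carbonyl. The precursor is therefore the phenacyl isovalerate of the acetophenone, with the phenol masked as an allyl ether because an aryl tiglate would not survive the ylide.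

Key step: step 6

Assumption: the (R)-binaphthoxide catalyst is taken to deliver the ylide to the Re face of ketone 10 (O > CH2O-acyl > aryl), with the acyloxymethyl arm behaving as methyl does in aryl methyl ketones; this sense is not established for such a ketone, so a pilot run with both ligand antipodes decides, and the (S)-ligand is used if the sense is reversed.

**Step 1**
Reactants: 1 4-methoxy-3-methylphenol; 2 acetic anhydride
Product: 4 1-(2-hydroxy-5-methoxy-4-methylphenyl)ethan-1-one, via 4-methoxy-3-methylphenyl acetate 3 (not isolated)
Conditions: Ac2O (1.2 equiv), BF3·OEt2 (3 equiv), 90 °C; then H2O/MeOH, 60 °C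
Reagents that add atoms: acetic anhydride (compound 2), CC(=O)OC(C)=O
Why: O-acetylation followed by a BF3-promoted Fries rearrangement should place the acetyl group ortho to the hydroxyl at the unhindered C6 (para to the methyl group; the position para to oxygen is blocked by OMe), the chelated ortho-hydroxy ketone being the thermodynamic sink.

**Step 2**
Reactants: 4 1-(2-hydroxy-5-methoxy-4-methylphenyl)ethan-1-one; 5 allyl bromide
Product: 6 1-[5-methoxy-4-methyl-2-(prop-2-en-1-yloxy)phenyl]ethan-1-one
Conditions: K2CO3, DMF, 50 °C
Reagents that add atoms: allyl bromide (compound 5), C=CCBr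
Why: Williamson ether synthesis (phenoxide SN2 on allyl bromide) well below aromatic Claisen temperatures; masking the phenol at this point also prevents the later phenacyl bromide from closing to a benzofuran-3-one.

**Step 3**
Reactants: 6 1-[5-methoxy-4-methyl-2-(prop-2-en-1-yloxy)phenyl]ethan-1-one
Product: 8 2-bromo-1-[5-methoxy-4-methyl-2-(prop-2-en-1-yloxy)phenyl]ethan-1-one, via trimethylsilyl enol ether 7 (not isolated)
Conditions: LiN(SiMe3)2, Me3SiCl, THF, −78 °C; then N-bromosuccinimide, −78 → 0 °C
Reagents that add atoms: N-bromosuccinimide, O=C1CCC(=O)N1Br (Br of 8); chlorotrimethylsilane, C[Si](C)(C)Cl (Me3Si of intermediate 7 only)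
Why: α-Bromination of a ketone through its silyl enol ether: the only enolisable position is silylated, and enol silane 7 should take up bromine from NBS at carbon far faster than the electron-rich arene or the allyl double bond, which free bromine would not spare.

**Step 4**
Reactants: 8 2-bromo-1-[5-methoxy-4-methyl-2-(prop-2-en-1-yloxy)phenyl]ethan-1-one; 9 isovaleric acid
Product: 10 2-[5-methoxy-4-methyl-2-(prop-2-en-1-yloxy)phenyl]-2-oxoethyl 3-methylbutanoate
Conditions: Cs2CO3 (0.6 equiv), DMF, 20 °C (acid and carbonate premixed, then 8 added)
Reagents that add atoms: isovaleric acid (compound 9), CC(C)CC(=O)O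
Why: Carboxylate alkylation, an SN2 displacement of the activated phenacyl bromide by the weakly basic cesium carboxylate, should give the α-acyloxy ketone cleanly.

**Step 5**
Reactants: 11 trimethylsulfoxonium iodide
Product: 12 dimethyloxosulfonium methylide (titrated THF solution)
Conditions: NaH, THF, reflux; filtration under argon
Reagents that add atoms: none
Why: Irreversible deprotonation of a sulfoxonium methyl group by hydride with loss of H2 gives the stabilised Corey–Chaykovsky ylide, free of excess base.

**Step 6**
Reactants: 10 2-[5-methoxy-4-methyl-2-(prop-2-en-1-yloxy)phenyl]-2-oxoethyl 3-methylbutanoate; 12 dimethyloxosulfonium methylide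
Product: 14 {(2R)-2-[5-methoxy-4-methyl-2-(prop-2-en-1-yloxy)phenyl]oxiran-2-yl}methyl 3-methylbutanoate, via sulfoxonium betaine 13 (not isolated)
Conditions: 12 (1.2 equiv, slow addition), LaLi3[(R)-binaphthoxide]3 (trivalent lanthanum, 5 mol %), (2,4,6-(MeO)3C6H2)3P=O (5 mol %), 5 Å MS, THF, 20 °C
Reagents that add atoms: dimethyloxosulfonium methylide (compound 12), C[S+](C)(=O)[CH2-]
Why: The lanthanum centre binds and activates the ketone oxygen while a lithium binaphthoxide arm positions the ylide, so that the ylide carbon adds to the Re face (O > CH2O-acyl > aryl) to give betaine 13, whose alkoxide then expels dimethyl sulfoxide from the neighbouring CH2. The closest known reaction is the catalytic asymmetric Corey–Chaykovsky epoxidation of aryl methyl ketones with this heterobimetallic catalyst and a phosphine oxide additive, the acyloxymethyl arm here taking the place of methyl. The oxirane closes by a 3-exo-tet displacement, which cannot disturb the stereocentre already fixed in the addition. That stereocentre, the quaternary oxirane carbon (R), is controlled by the catalyst alone, which must tell the flat aryl group from the CH2O-acyl arm. The step needs facial selectivity and chemoselectivity for the ketone: the substrate offers only a sluggish aliphatic ester as a second electrophile, because the phenol is an allyl ether (no aryl ester, no enoate open to cyclopropanation), and 1.2 equiv of the mild ylide at 20 °C should avoid ring expansion to an oxetane.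

**Step 7**
Reactants: 14 {(2R)-2-[5-methoxy-4-methyl-2-(prop-2-en-1-yloxy)phenyl]oxiran-2-yl}methyl 3-methylbutanoate
Product: 15 [(2R)-2-(2-hydroxy-5-methoxy-4-methylphenyl)oxiran-2-yl]methyl 3-methylbutanoate
Conditions: Pd(PPh3)4 (zerovalent palladium, 3 mol %), N-methylaniline (1.5 equiv), THF, 20 °C; pH 7 buffer wash, crude used at once
Reagents that add atoms: none
Why: Tsuji–Trost deallylation: zerovalent palladium ionises the aryl allyl ether to a π-allyl complex that the weakly basic, weakly nucleophilic amine captures, so the phenol is released without phenoxide build-up and the oxirane, the ester and the stereocentre should stay untouched.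

**Step 8**
Reactants: 15 [(2R)-2-(2-hydroxy-5-methoxy-4-methylphenyl)oxiran-2-yl]methyl 3-methylbutanoate; 16 tigloyl chloride
Product: 17 4-methoxy-5-methyl-2-[(2R)-2-{[(3-methylbutanoyl)oxy]methyl}oxiran-2-yl]phenyl (2E)-2-methylbut-2-enoate
Conditions: 16 (2 equiv), pyridine, DMAP (10 mol %), CH2Cl2, −20 → 0 °C
Reagents that add atoms: tigloyl chloride (compound 16), C/C=C(\C)C(Cl)=O
Why: DMAP-catalysed Einhorn acylation of the phenol through the acylpyridinium ion should be fast in the cold, pyridine being too weak a base to form a phenoxide that could open the neighbouring oxirane or to deconjugate the acyl chloride through a vinylketene, so the stable (E)-geometry is kept.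

**Compound list**
1 | 4-methoxy-3-methylphenol | Cc1cc(O)ccc1OC | starting material
2 | acetic anhydride | CC(=O)OC(C)=O | starting material
3 | 4-methoxy-3-methylphenyl acetate (not isolated) | CC(=O)Oc1ccc(OC)c(C)c1 | intermediate
4 | 1-(2-hydroxy-5-methoxy-4-methylphenyl)ethan-1-one | CC(=O)c1cc(OC)c(C)cc1O | intermediate
5 | allyl bromide (3-bromoprop-1-ene) | C=CCBr | starting material
6 | 1-[5-methoxy-4-methyl-2-(prop-2-en-1-yloxy)phenyl]ethan-1-one | C=CCOc1cc(C)c(OC)cc1C(C)=O | intermediate
7 | trimethyl({1-[5-methoxy-4-methyl-2-(prop-2-en-1-yloxy)phenyl]ethenyl}oxy)silane (not isolated) | C=CCOc1cc(C)c(OC)cc1C(=C)O[Si](C)(C)C | intermediate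
8 | 2-bromo-1-[5-methoxy-4-methyl-2-(prop-2-en-1-yloxy)phenyl]ethan-1-one | C=CCOc1cc(C)c(OC)cc1C(=O)CBr | intermediate
9 | isovaleric acid (3-methylbutanoic acid) | CC(C)CC(=O)O | starting material
10 | 2-[5-methoxy-4-methyl-2-(prop-2-en-1-yloxy)phenyl]-2-oxoethyl 3-methylbutanoate | C=CCOc1cc(C)c(OC)cc1C(=O)COC(=O)CC(C)C | intermediate
11 | trimethylsulfoxonium iodide | C[S+](C)(C)=O.[I-] | starting material
12 | dimethyloxosulfonium methylide (THF solution) | C[S+](C)(=O)[CH2-] | intermediate
13 | (2S)-1-[dimethyl(oxo)-λ6-sulfaniumyl]-2-[5-methoxy-4-methyl-2-(prop-2-en-1-yloxy)phenyl]-3-[(3-methylbutanoyl)oxy]propan-2-olate (betaine, not isolated; S only because CH2S outranks CH2O) | C=CCOc1cc(C)c(OC)cc1[C@]([O-])(COC(=O)CC(C)C)C[S+](C)(C)=O | intermediate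
14 | {(2R)-2-[5-methoxy-4-methyl-2-(prop-2-en-1-yloxy)phenyl]oxiran-2-yl}methyl 3-methylbutanoate | C=CCOc1cc(C)c(OC)cc1[C@]1(COC(=O)CC(C)C)CO1 | intermediate
15 | [(2R)-2-(2-hydroxy-5-methoxy-4-methylphenyl)oxiran-2-yl]methyl 3-methylbutanoate | Oc1cc(C)c(OC)cc1[C@]1(COC(=O)CC(C)C)CO1 | intermediate
16 | tigloyl chloride [(2E)-2-methylbut-2-enoyl chloride] | C/C=C(\C)C(Cl)=O | starting material
17 | 4-methoxy-5-methyl-2-[(2R)-2-{[(3-methylbutanoyl)oxy]methyl}oxiran-2-yl]phenyl (2E)-2-methylbut-2-enoate | C/C=C(\C)C(=O)Oc1cc(C)c(OC)cc1[C@]1(COC(=O)CC(C)C)CO1 | target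

**Step count**
Total: 8 steps. Longest linear sequence: 7 steps (steps 1, 2, 3, 4, 6, 7, 8); step 5 is a one-step reagent branch.

**Steps most likely to fail**

1. Step 6. Facial discrimination may be poor, because the acyloxymethyl arm is larger and more Lewis-basic than the methyl group the catalyst is known to handle and may chelate the metal together with the ortho-allyloxy oxygen. Conversion may also suffer from enolisation or from acyl transfer to the ylide. The fallback makes the oxirane by oxygen transfer to an alkene instead of carbon transfer to a ketone; it sets out from 10 and returns at 14. Ketone 10 is methylenated (Ph3P=CH2, THF, 0 °C) to 2-[5-methoxy-4-methyl-2-(prop-2-en-1-yloxy)phenyl]prop-2-en-1-yl 3-methylbutanoate F1. Methanolysis (K2CO3, MeOH, 20 °C) should give 2-[5-methoxy-4-methyl-2-(prop-2-en-1-yloxy)phenyl]prop-2-en-1-ol F2. Katsuki–Sharpless epoxidation [Ti(OiPr)4, L-(+)-diethyl tartrate, tBuOOH, 4 Å MS, CH2Cl2, −20 °C] should then give {(2S)-2-[5-methoxy-4-methyl-2-(prop-2-en-1-yloxy)phenyl]oxiran-2-yl}methanol F3; the isolated allyl ether double bond is not an allylic alcohol and stays inert. Acylation with isovaleryl chloride and pyridine at 0 °C leads to 14; the descriptor changes from S to R only because the acylated arm gains priority.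

2. Step 7 (the same hazard continues into step 8). Once the allyl group is gone, the ortho-hydroxyl may attack the oxirane CH2 and close a 3-hydroxy-2,3-dihydrobenzofuran, or may take over the isovaleryl group, before it is acylated. The fallback avoids a free phenol altogether; it sets out from 14 and arrives directly at 17, bypassing 15. Palladium-catalysed hydrostannolysis of the allyl aryl ether [Bu3SnH (1.05 equiv), Pd(PPh3)4 (zerovalent palladium, 2 mol %), CH2Cl2, 20 °C] should give propene and the covalent tin phenoxide [(2R)-2-{5-methoxy-4-methyl-2-[(tributylstannyl)oxy]phenyl}oxiran-2-yl]methyl 3-methylbutanoate F4. Tigloyl chloride is then added to the same flask and acylates the Sn–O bond.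

3. Step 3. Bromine may also enter the activated ring (the position between the allyloxy and methyl groups) or add to the allyl double bond, and a second bromination at the α-carbon is possible. The fallback installs the α-oxygen by oxygen transfer instead of halogenation and displacement; it sets out from 6 and returns at 10. Enol silane 7, made from 6 as in step 3, undergoes Rubottom oxidation (mCPBA, NaHCO3, CH2Cl2, −20 °C; then citric acid, MeOH) to 2-hydroxy-1-[5-methoxy-4-methyl-2-(prop-2-en-1-yloxy)phenyl]ethan-1-one F5; the enol ether should react far faster than the terminal alkene. F5 is esterified with isovaleryl chloride and pyridine (CH2Cl2, 0 °C) to give 10.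

**Further compounds**
F1 | step 6 | 2-[5-methoxy-4-methyl-2-(prop-2-en-1-yloxy)phenyl]prop-2-en-1-yl 3-methylbutanoate | C=CCOc1cc(C)c(OC)cc1C(=C)COC(=O)CC(C)C
F2 | step 6 | 2-[5-methoxy-4-methyl-2-(prop-2-en-1-yloxy)phenyl]prop-2-en-1-ol | C=CCOc1cc(C)c(OC)cc1C(=C)CO
F3 | step 6 | {(2S)-2-[5-methoxy-4-methyl-2-(prop-2-en-1-yloxy)phenyl]oxiran-2-yl}methanol | C=CCOc1cc(C)c(OC)cc1[C@]1(CO)CO1
F4 | step 7 | [(2R)-2-{5-methoxy-4-methyl-2-[(tributylstannyl)oxy]phenyl}oxiran-2-yl]methyl 3-methylbutanoate | CCCC[Sn](CCCC)(CCCC)Oc1cc(C)c(OC)cc1[C@]1(COC(=O)CC(C)C)CO1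
F5 | step 3 | 2-hydroxy-1-[5-methoxy-4-methyl-2-(prop-2-en-1-yloxy)phenyl]ethan-1-one | C=CCOc1cc(C)c(OC)cc1C(=O)CO
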